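**Plan**

1. Cuts: first the acrylate Cα=Cβ bond. Cβ is a formyl carbon on C1′ of ring C (the caffeoyl benzene ring). Cα and the ester carbonyl come from a malonic half-ester that already holds the ester C–O bond to the carbinol oxygen. Then the C4′–O bond of the diaryl ether, then C3=C4 and O1–C2 of the pyranone ring B.
2. Enabling feature: the ether oxygen sits on C3 of ring B, where it is the enol oxygen of a chroman-2,3-dione (a stable, acidic 3-hydroxycoumarin). The ether carbon C4′ of ring C is para to C1′. With a formyl group on C1′, a C4′–F bond is open to SNAr by that enolate, and the same formyl group later becomes Cβ.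
3. Forward: ring B is closed onto the ring A salicylaldehyde with oxygen already on C3 (steps 1–2). The coumarin enolate is arylated with ring C (step 3) and the methyl ethers are removed (step 4). The danshensu malonate (steps 5–6) is joined by a decarboxylative Knoevenagel–Doebner condensation (step 7), and the allyl groups are removed (step 8).
4. Stereochemistry: the (R) carbinol center is taken from (R)-danshensu and no bond to it is broken. The (E) alkene arises in the decarboxylative condensation, which funnels both arylidene isomers to the E product.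

Key step: step 3

Assumption: sodium danshensu (9) is bought as the single (R) enantiomer, which is the configuration required at the carbinol carbon of the target.

**Route**

Step 1
Reactants: 1 2-hydroxy-4,5-dimethoxybenzaldehyde; 2 N-acetylglycine
Product: 3 N-(6,7-dimethoxy-2-oxo-2H-chromen-3-yl)acetamide (3-acetamido-6,7-dimethoxycoumarin)
Conditions: Ac2O, NaOAc, 110 °C
Reagents that add atoms: none
Why: Erlenmeyer–Plöchl (Perkin-type) condensation, in which the activated N-acetylglycine condenses with the formyl group and the ortho hydroxyl closes the pyranone ring, the standard entry to 3-acetamidocoumarins.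

Step 2
Reactants: 3 N-(6,7-dimethoxy-2-oxo-2H-chromen-3-yl)acetamide
Product: 5 3-hydroxy-6,7-dimethoxy-2H-chromen-2-one, via 3-amino-6,7-dimethoxycoumarin 4 (not isolated)
Conditions: 3 M aq. HCl, reflux
Reagents that add atoms: water, O
Why: Acid hydrolysis of the enamide and then of the enamine (through its iminium tautomer) should give the 2,3-dione, which is obtained as its conjugated enol, while the aryl methyl ethers and the lactone are stable to aqueous HCl.

Step 3
Reactants: 5 3-hydroxy-6,7-dimethoxy-2H-chromen-2-one; 6 4-fluoro-3-methoxybenzaldehyde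
Product: 7 4-[(6,7-dimethoxy-2-oxo-2H-chromen-3-yl)oxy]-3-methoxybenzaldehyde
Conditions: Cs2CO3, DMSO, 100 °C, Ar
Reagents that add atoms: none
Why: Addition–elimination SNAr: the cesium enolate of 5 (the oxygen on C3 of ring B) adds at C4′ of 6, the charge of the Meisenheimer intermediate is taken up by the formyl group on the para carbon C1′, and fluoride leaves. The closest known reaction type is the diaryl ether synthesis from 4-fluorobenzaldehydes and phenoxides or other acidic enols in dipolar aprotic solvents. No ring is closed and no stereocenter is formed. The step needs O- rather than C4-arylation of the ambident enolate and needs the lactone and the formyl group to survive: the charge-controlled SNAr transition state favours the oxygen terminus over the softer C4 terminus, dry carbonate should not open the lactone, and the aldehyde has no α-hydrogen. The site of the ether on ring C is fixed by the position of fluorine, so the ring C oxygens need not be told apart, and all three methoxy groups are inert. The formyl group that activates this step is kept as the electrophile for step 7.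

Step 4
Reactants: 7 4-[(6,7-dimethoxy-2-oxo-2H-chromen-3-yl)oxy]-3-methoxybenzaldehyde
Product: 8 4-[(6,7-dihydroxy-2-oxo-2H-chromen-3-yl)oxy]-3-hydroxybenzaldehyde
Conditions: BBr3, CH2Cl2, −78 °C to rt; then H2O
Reagents that add atoms: none
Why: Lewis acid O-demethylation with BBr3 (bromide attacks the methyl carbon of each boron–ether adduct in an SN2 step) should free the three phenols, while the diaryl ether, the lactone and the formyl group are not cleaved and are recovered on aqueous work-up.

Step 5
Reactants: 9 sodium (R)-3-(3,4-dihydroxyphenyl)-2-hydroxypropanoate (sodium danshensu)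
Product: 10 allyl (R)-3-[3,4-bis(allyloxy)phenyl]-2-hydroxypropanoate
Conditions: allyl bromide, K2CO3, DMF, rt, N2
Reagents that add atoms: allyl bromide, C=CCBr
Why: Williamson ether synthesis and carboxylate O-alkylation: carbonate deprotonates only the two phenols beside the carboxylate, so the secondary alcohol should stay free, and the (R) center is not touched.

Step 6
Reactants: 10 allyl (R)-3-[3,4-bis(allyloxy)phenyl]-2-hydroxypropanoate; 11 Meldrum's acid (2,2-dimethyl-1,3-dioxane-4,6-dione)
Product: 12 3-{[(2R)-1-(allyloxy)-3-[3,4-bis(allyloxy)phenyl]-1-oxopropan-2-yl]oxy}-3-oxopropanoic acid (malonic half-ester)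
Conditions: toluene, 100 °C
Reagents that add atoms: none
Why: Thermal ring-opening acylation of the alcohol by Meldrum's acid with loss of acetone should give the malonic half-ester without a coupling reagent, and the C–O bond at the stereocenter is not broken, so the configuration is retained.

Step 7
Reactants: 8 4-[(6,7-dihydroxy-2-oxo-2H-chromen-3-yl)oxy]-3-hydroxybenzaldehyde; 12 malonic half-ester
Product: 14 allyl (R)-3-[3,4-bis(allyloxy)phenyl]-2-{[(E)-3-{4-[(6,7-dihydroxy-2-oxo-2H-chromen-3-yl)oxy]-3-hydroxyphenyl}prop-2-enoyl]oxy}propanoate, via arylidene malonic half-ester 13 (not isolated)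
Conditions: pyridine, piperidine (cat.), 45 °C, Ar
Reagents that add atoms: none
Why: Knoevenagel–Doebner condensation of a malonic half-ester, in which the arylidene malonic acid loses CO2 in pyridine to give the thermodynamically favoured (E)-cinnamate from either arylidene isomer, a reaction type that tolerates free phenolic hydroxyls on the aldehyde.

Step 8
Reactants: 14 allyl (R)-3-[3,4-bis(allyloxy)phenyl]-2-{[(E)-3-{4-[(6,7-dihydroxy-2-oxo-2H-chromen-3-yl)oxy]-3-hydroxyphenyl}prop-2-enoyl]oxy}propanoate
Product: 15 (R)-3-(3,4-dihydroxyphenyl)-2-{[(E)-3-{4-[(6,7-dihydroxy-2-oxo-2H-chromen-3-yl)oxy]-3-hydroxyphenyl}prop-2-enoyl]oxy}propanoic acid (CNP0318082.1)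
Conditions: Pd(PPh3)4 (cat.), morpholine, THF, rt, Ar; then dil. aq. HCl
Reagents that add atoms: none
Why: Tsuji–Trost deallylation, in which zerovalent palladium ionizes the allyl ester and the two aryl allyl ethers to π-allyl complexes that morpholine traps, under conditions that should leave the cinnamate ester, the lactone, the (E) alkene and the stereocenter untouched.

**Compound list**

1 | 2-hydroxy-4,5-dimethoxybenzaldehyde | COc1cc(O)c(C=O)cc1OC | starting material
2 | N-acetylglycine | CC(=O)NCC(=O)O | starting material
3 | N-(6,7-dimethoxy-2-oxo-2H-chromen-3-yl)acetamide | CC(=O)Nc1cc2cc(OC)c(OC)cc2oc1=O | intermediate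
4 | 3-amino-6,7-dimethoxy-2H-chromen-2-one | Nc1cc2cc(OC)c(OC)cc2oc1=O | intermediate (not isolated)
5 | 3-hydroxy-6,7-dimethoxy-2H-chromen-2-one | Oc1cc2cc(OC)c(OC)cc2oc1=O | intermediate
6 | 4-fluoro-3-methoxybenzaldehyde | COc1cc(C=O)ccc1F | starting material
7 | 4-[(6,7-dimethoxy-2-oxo-2H-chromen-3-yl)oxy]-3-methoxybenzaldehyde | COc1cc(C=O)ccc1Oc1cc2cc(OC)c(OC)cc2oc1=O | intermediate
8 | 4-[(6,7-dihydroxy-2-oxo-2H-chromen-3-yl)oxy]-3-hydroxybenzaldehyde | O=Cc1ccc(Oc2cc3cc(O)c(O)cc3oc2=O)c(O)c1 | intermediate
9 | sodium (R)-3-(3,4-dihydroxyphenyl)-2-hydroxypropanoate (sodium danshensu) | [Na+].[O-]C(=O)[C@H](O)Cc1ccc(O)c(O)c1 | starting material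
10 | allyl (R)-3-[3,4-bis(allyloxy)phenyl]-2-hydroxypropanoate | O[C@H](Cc1ccc(OCC=C)c(OCC=C)c1)C(=O)OCC=C | intermediate
11 | Meldrum's acid (2,2-dimethyl-1,3-dioxane-4,6-dione) | CC1(C)OC(=O)CC(=O)O1 | starting material
12 | 3-{[(2R)-1-(allyloxy)-3-[3,4-bis(allyloxy)phenyl]-1-oxopropan-2-yl]oxy}-3-oxopropanoic acid | OC(=O)CC(=O)O[C@H](Cc1ccc(OCC=C)c(OCC=C)c1)C(=O)OCC=C | intermediate
13 | 2-{[(2R)-1-(allyloxy)-3-[3,4-bis(allyloxy)phenyl]-1-oxopropan-2-yl]oxycarbonyl}-3-{4-[(6,7-dihydroxy-2-oxo-2H-chromen-3-yl)oxy]-3-hydroxyphenyl}prop-2-enoic acid (arylidene malonic half-ester, E/Z mixture at the new alkene) | OC(=O)C(=Cc1ccc(Oc2cc3cc(O)c(O)cc3oc2=O)c(O)c1)C(=O)O[C@H](Cc1ccc(OCC=C)c(OCC=C)c1)C(=O)OCC=C | intermediate (not isolated)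
14 | allyl (R)-3-[3,4-bis(allyloxy)phenyl]-2-{[(E)-3-{4-[(6,7-dihydroxy-2-oxo-2H-chromen-3-yl)oxy]-3-hydroxyphenyl}prop-2-enoyl]oxy}propanoate | O=C(/C=C/c1ccc(Oc2cc3cc(O)c(O)cc3oc2=O)c(O)c1)O[C@H](Cc1ccc(OCC=C)c(OCC=C)c1)C(=O)OCC=C | intermediate
15 | (R)-3-(3,4-dihydroxyphenyl)-2-{[(E)-3-{4-[(6,7-dihydroxy-2-oxo-2H-chromen-3-yl)oxy]-3-hydroxyphenyl}prop-2-enoyl]oxy}propanoic acid | O=C(/C=C/c1ccc(Oc2cc3cc(O)c(O)cc3oc2=O)c(O)c1)O[C@H](Cc1ccc(O)c(O)c1)C(=O)O | target

**Count and risks**

Total step count: 8. Longest linear sequence: 6 (steps 1, 2, 3, 4, 7, 8); the danshensu branch (steps 5, 6) joins at step 7.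

Steps most likely to fail:

Step 3. The fluoroarene is only moderately activated, because the ortho methoxy group donates into C4′. At the temperature that the substitution needs, opening of the lactone or aldol-type attack of C4 of the enolate on the formyl group may outrun the ether formation. The fallback sets out from 5 and comes back at 7. Compound 5 would be coupled with commercial (4-formyl-2-methoxyphenyl)boronic acid in a Chan–Lam O-arylation (Cu(OAc)2, pyridine, 4 Å molecular sieves, CH2Cl2, air, rt). The aryl group is then delivered from boron to the enol oxygen at a copper center that cycles between the divalent and trivalent states, so no SNAr activation and no heating are required. This fallback makes no compound outside the compound list (F0).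

Step 7. Phenoxide formation on rings A and C in pyridine may lower the electrophilicity of the formyl group, so that plain decarboxylation of the half-ester to the acetate outruns the condensation. The fallback sets out from 10 and 8 and comes back at 14.
- Alcohol 10 would be esterified with bromoacetic acid (DCC, DMAP cat., CH2Cl2, 0 °C) to allyl (R)-3-[3,4-bis(allyloxy)phenyl]-2-(2-bromoacetoxy)propanoate F1.
- PPh3 in toluene at rt should convert it to {2-[(2R)-1-(allyloxy)-3-[3,4-bis(allyloxy)phenyl]-1-oxopropan-2-yl]oxy-2-oxoethyl}triphenylphosphonium bromide F2.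
- Aqueous Na2CO3/CH2Cl2 should give the stabilized ylide allyl (R)-3-[3,4-bis(allyloxy)phenyl]-2-[(triphenylphosphoranylidene)acetoxy]propanoate F3.
- A Wittig reaction of the ylide with aldehyde 8 (THF, 60 °C) should give 14. Stabilized ylides are E-selective and tolerate free phenols.

Step 8. Removal of three allyl groups from the fully assembled polyphenol may stay incomplete, the π-allyl palladium intermediate may re-allylate the free catechol oxygens of rings A and C, and the amine may degrade the ester. The fallback sets out from 12 and comes back at 15. The allyl groups would be removed from 12 before the union (Pd(PPh3)4 cat., morpholine, THF, rt; acidic work-up), where no catechol, lactone or cinnamate is present, to give (R)-2-[(carboxyacetyl)oxy]-3-(3,4-dihydroxyphenyl)propanoic acid F4. Knoevenagel–Doebner condensation of this acid with 8 (pyridine, piperidine cat., 45 °C) would pass through 2-{[(1R)-1-carboxy-2-(3,4-dihydroxyphenyl)ethoxy]carbonyl}-3-{4-[(6,7-dihydroxy-2-oxo-2H-chromen-3-yl)oxy]-3-hydroxyphenyl}prop-2-enoic acid F5 and should give 15 directly, so the last step is a union without protecting groups.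

**Further compounds**

F0 | step 3 | none | none
F1 | step 7 | allyl (R)-3-[3,4-bis(allyloxy)phenyl]-2-(2-bromoacetoxy)propanoate | BrCC(=O)O[C@H](Cc1ccc(OCC=C)c(OCC=C)c1)C(=O)OCC=C
F2 | step 7 | {2-[(2R)-1-(allyloxy)-3-[3,4-bis(allyloxy)phenyl]-1-oxopropan-2-yl]oxy-2-oxoethyl}triphenylphosphonium bromide | [Br-].O=C(C[P+](c1ccccc1)(c1ccccc1)c1ccccc1)O[C@H](Cc1ccc(OCC=C)c(OCC=C)c1)C(=O)OCC=C
F3 | step 7 | allyl (R)-3-[3,4-bis(allyloxy)phenyl]-2-[(triphenylphosphoranylidene)acetoxy]propanoate | O=C(C=P(c1ccccc1)(c1ccccc1)c1ccccc1)O[C@H](Cc1ccc(OCC=C)c(OCC=C)c1)C(=O)OCC=C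
F4 | step 8 | (R)-2-[(carboxyacetyl)oxy]-3-(3,4-dihydroxyphenyl)propanoic acid | OC(=O)CC(=O)O[C@H](Cc1ccc(O)c(O)c1)C(=O)O
F5 | step 8 | 2-{[(1R)-1-carboxy-2-(3,4-dihydroxyphenyl)ethoxy]carbonyl}-3-{4-[(6,7-dihydroxy-2-oxo-2H-chromen-3-yl)oxy]-3-hydroxyphenyl}prop-2-enoic acid (E/Z mixture at the new alkene) | OC(=O)C(=Cc1ccc(Oc2cc3cc(O)c(O)cc3oc2=O)c(O)c1)C(=O)O[C@H](Cc1ccc(O)c(O)c1)C(=O)O
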